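Atom numbering used throughout (elemane numbering): ring carbons C5–C10; C1=C2 is the vinyl group on C10 and C14 its methyl; C3=C4(–C15) is the 2‑propenoic acid unit on C5; C11(=C13)–C12 is the lactone unit on C7; oxygen sits on C6 (lactone) and C8 (angelate). "α" means the ring face opposite to C14.

## Structural features

The target has one carbocycle, the cyclohexane C5–C10, trans‑fused along C6–C7 to an α‑methylene‑γ‑butyrolactone (O–C6, C12=O, C11=C13). C10 is quaternary (methyl C14 and vinyl C1=C2), C5 carries a 2‑propenoic acid (C4=C3, C15OOH), C8 carries an angelate and C9 is the only unsubstituted ring carbon. The five stereocenters C10, C5, C6, C7 and C8 are contiguous, and every ring substituent except the axial C14 methyl is equatorial. Fragile groups are the (Z)‑configured angelate (Z to E isomerization), two Michael acceptors (methylene lactone and acrylic acid), the C5–H that is allylic and next to C6, and the free acid. The real difficulty is the vicinal pair C5/C10: the methyl and vinyl groups on C10 are sterically almost equal (similar A values), so neither thermodynamic equilibration nor simple steric approach control can tell them apart; they have to be set by a stereospecific event. A second point is the pseudo‑symmetry about C6: C5 and C7 both carry an acrylate carbon, but only the C7 unit is lactonized. The key step exploits the array C2=C1–C10–C5–C6: the C10 vinyl group together with C5 and C6 is a pent‑4‑enoic acid retron, and the acrylate unit (C3, C4, C15) with C5 and C6 is the carbon skeleton of itaconic acid. A [3,3] shift of an open‑chain allylic itaconate therefore creates the C5–C10 bond, both stereocenters, the vinyl group and the intact acrylate before any ring exists.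

## Logic of the disconnections

27 to 26 to 23 + 24. The bonds cut are the O–C(CH3)3 bond of the C15 ester and the acyl C–O bond at C8. The angelate is the most isomerization‑prone group and is therefore put on last; 24 is commercial. The forward demand is acylation of a hindered equatorial secondary alcohol without Z to E isomerization, and an acidolysis at C15 that leaves the angelate and the lactone alone.

23 to 22 to 19. The bonds cut are C6–C7 and O6–C12, the two bonds shared by the carbocycle and the lactone. A 2‑(metallomethyl)enoate that attacks a C6 aldehyde through C7 closes the cyclohexane, creates the C11=C13 methylene and sets up lactonization in one operation. The gain is that the bicycle becomes an open chain and C6 and C7 disappear as stereocenters. The demands are a trans‑diequatorial closure, lactonization onto C12 and not C15 (hence methyl ester at C12 and tert‑butyl ester at C15), and no loss of the C8 oxygen from the allylmetal.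

19 to 17 to 16 to 14 + 15, and 14 to 13 to 12. The bond cut is C7–C11 (plus C13–Br and the oxidation levels at C6 and C7). The three lactone carbons C11, C12 and C13 come from commercial 15 by addition to a C7 aldehyde. The demand is that the α‑oxygenated C8 centre survives; C6 is kept as the carboxylic acid until the last moment so that C5–H is not enolizable during these steps.

12 to 9 (key). The bond cut is C5–C10, with reconnection of O to C2 (retro‑[3,3]). Both stereocenters, including the quaternary one, vanish, the vinyl group becomes an (E)‑trisubstituted allylic ester, and the molecule falls into an allylic alcohol and a C5 diacid. The forward step needs a defined (E) alkene, a defined enolate geometry, regioselective enolization at C5 and control of the absolute sense by a chiral boron controller.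

9 to 8 to 6 + 7. The bonds cut are the two ester C–O bonds. 7 is the commercial anhydride that already contains C3, C4, C5, C6 and C15 with the methylene in place. The demand is opening at the non‑conjugated carbonyl (C6).

6 to 3 to 2 to 1. The bonds cut are C1–C2 and C10–C14 (carbometalation of an alkyne, then hydroxymethylation) and C9–C10 (acetylide opening of an epoxide). The chain is reduced to 1, which supplies C7, C8, C9 and the C8 configuration. The demand is syn carbometalation so that the alkene is (E).

## Other disconnections considered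

Alternative 1: the route that comes to mind first cuts C10–C14 by conjugate addition on a cyclohexenone. Enone A1 would take Me2CuLi anti to the C8 silyloxy group to give ketone A2 with the correct C8/C10 relation; C5 and C7 would then be alkylated through the C6 ketone enolates and the ketone reduced and lactonized. The grounds against it are structural. The C6 ketone must be reduced by axial hydride delivery on the face that carries the axial C14 methyl (a syn‑axial interaction), so small hydrides should favour the axial alcohol and a cis lactone. The enolate toward C7 has the C8 silyloxy group in the β position (E1cB risk). Alkylation at C5 is next to the quaternary carbon, and both acrylate units need separate enolate methylenations in each other's presence. The step count is not lower.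

Alternative 2: the biomimetic cut is the same C5–C10 bond, made by a Cope rearrangement of the ten‑membered (E,E)‑diene lactone A3 (ring contraction from ten to six). The chair transition state would give the right C5/C10 relation, but A3 itself needs a macrocyclization of a long chain with three stereocenters in place. Its C4=C5 double bond must hold an ester at C4 cis to C6, an arrangement that is geometrically labile during chain assembly. The Cope step is also an equilibrium reached only at high temperature. The chosen [3,3] shift is the open‑chain oxygen analogue: same bond, same chair logic, no ring to build, and irreversible because a carboxylic acid is formed.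

Alternative 3: a (2+2) photocycloaddition of enone A4 with cyclobutene ester A5 would form C5–C4 and C10–C1. Thermal cycloreversion of photoadduct A6 (cleavage of C1–C4 and C2–C3) would then release the vinyl group and the acrylate in the right oxidation state in two steps. The mechanistic objection is stereochemical. The cis ring fusion of A6 places both new bonds on the same ring face, which leads to the C5‑epimeric (cis) series. Epimerization next to the C6 ketone can only repair this if C10 is already correct relative to C8, which would require cycloaddition syn to the C8 silyloxy group, against the expected steric preference. Because methyl and vinyl are of similar size there is no thermodynamic bias to fall back on.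

Key step: step 6

Assumption: the (R,R) boron controller is taken to induce the (5R,10S) sense by analogy with other (E)‑3‑methylalk‑2‑enyl esters; if the sense were opposite, the equally accessible (S,S) controller would be used. The controller is made beforehand from (R,R)‑1,2‑diphenylethane‑1,2‑diamine, 3,5‑bis(trifluoromethyl)benzenesulfonyl chloride and BBr3 and is treated as a reagent.

## Route

Step 1
Reactants: 1 (R)-glycidol
Product: 2 (2S)-pent-4-yne-1,2-diol
Conditions: LiC≡CH·H2NCH2CH2NH2, DMSO, 0 to 25 °C; aq. NH4Cl
Reagents that add atoms: lithium acetylide (ethylenediamine complex), [Li]C#C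
Why: SN2 opening of the epoxide at its terminal carbon by acetylide (C9–C10 bond); the alkoxide of 1 can only undergo a degenerate Payne shift, and the C8 centre is not touched, so it keeps the configuration of 1.

Step 2
Reactants: 2 (2S)-pent-4-yne-1,2-diol
Product: 3 (4S)-4,5-bis[(tert-butyldimethylsilyl)oxy]pent-1-yne
Conditions: TBSCl, imidazole, DMF, 25 °C
Reagents that add atoms: tert-butyldimethylsilyl chloride, CC(C)(C)[Si](C)(C)Cl
Why: Standard silylation of both hydroxyls; the primary (C7) and secondary (C8) silyl ethers can later be told apart by rate of cleavage.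

Step 3
Reactants: 3 (4S)-4,5-bis[(tert-butyldimethylsilyl)oxy]pent-1-yne
Product: 6 (2E,5S)-5,6-bis[(tert-butyldimethylsilyl)oxy]-3-methylhex-2-en-1-ol, via alkenylalane 4 (not isolated), via lithium alanate 5 (not isolated)
Conditions: Me3Al, Cp2ZrCl2 (cat.), CH2Cl2, 0 to 25 °C; n-BuLi, THF, −78 °C; (CH2O)n, −78 to 25 °C
Reagents that add atoms: trimethylaluminium, C[Al](C)C; paraformaldehyde (as formaldehyde), C=O
Why: Negishi carboalumination adds methyl (C14) and aluminium syn across the alkyne, methyl to the internal carbon C10; hydroxymethylation of the alanate at C1 with retention gives the (E) alkene in which C9 is trans to C2.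

Step 4
Reactants: 6 (2E,5S)-5,6-bis[(tert-butyldimethylsilyl)oxy]-3-methylhex-2-en-1-ol; 7 itaconic anhydride
Product: 8 4-{[(2E,5S)-5,6-bis[(tert-butyldimethylsilyl)oxy]-3-methylhex-2-en-1-yl]oxy}-2-methylidene-4-oxobutanoic acid
Conditions: toluene, 70 °C, no base
Reagents that add atoms: none
Why: Alcoholysis of the unsymmetrical anhydride takes place at the non-conjugated, more electrophilic carbonyl (C6), leaving the conjugated carboxyl (C15) free; the absence of amine avoids migration of the exocyclic double bond.

Step 5
Reactants: 8 the hydrogen itaconate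
Product: 9 1-tert-butyl 4-[(2E,5S)-5,6-bis[(tert-butyldimethylsilyl)oxy]-3-methylhex-2-en-1-yl] 2-methylidenebutanedioate
Conditions: Me2NCH(OtBu)2, toluene, 80 °C
Reagents that add atoms: N,N-dimethylformamide di-tert-butyl acetal, CN(C)C(OC(C)(C)C)OC(C)(C)C
Why: Neutral tert-butylation of the conjugated acid by the amide acetal; the tert-butyl ester is chosen because it resists lactonization at C15 later and is removed by acid at the end.

Step 6
Reactants: 9 the allylic tert-butyl itaconate
Product: 12 (2R)-4-tert-butoxy-2-[(3S,5S)-5,6-bis[(tert-butyldimethylsilyl)oxy]-3-methylhex-1-en-3-yl]-3-methylidene-4-oxobutanoic acid, via boron ketene acetal 10 (not isolated), via acyloxyborane 11 (not isolated)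
Conditions: (4R,5R)-2-bromo-4,5-diphenyl-1,3-bis{[3,5-bis(trifluoromethyl)phenyl]sulfonyl}-1,3,2-diazaborolidine, Et3N, toluene–hexane, −78 °C, then −20 to 4 °C; aq. work-up
Reagents that add atoms: none
Why: The bromoborane binds the C6 ester carbonyl and Et3N removes a C5 proton (the only position that is both α to an ester and allylic), giving boron ketene acetal 10 with C4 anti to the O–B bond (E(O) geometry, as simple esters give under these conditions). On warming, the [3,3] shift C5=C6–O–C2–C1=C10 forms C5–C10 and C1=C2 through a chair; the closest known reaction type is the enantioselective boron-enolate variant of the Ireland–Claisen rearrangement, which has been applied to (E)-3-methylalk-2-enyl esters of β,γ-unsaturated acids. No ring is closed: C5 and C10 are joined in an open chain, and hydrolysis of acyloxyborane 11 frees the C6 acid. C10 is set by the (E) geometry of C1=C10 (C9 pseudo-equatorial, C14 pseudo-axial) together with the alkene face that is attacked. C5 is set relative to C10 by the E(O) geometry (C4 pseudo-axial), which gives the anti-type relation that becomes the trans arrangement of vinyl and acrylate on the later ring. The absolute sense (5R,10S) is imposed by the C2-symmetric sulfonamide ligand on boron, which distinguishes the two mirror-image chairs; the remote C8 centre has no influence and is not affected. The step needs enolization at C5 without migration of the C3=C4 double bond (soft enolization at −78 °C, no free strong base), E(O) geometry, and chair over boat (normal in open-chain cases). The shift is irreversible and delivers the vinyl/acrylate pair with C15 already at the acid oxidation level.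

Step 7
Reactants: 12 the bis-silyl ether acid
Product: 13 (2R)-4-tert-butoxy-2-[(3S,5S)-5-[(tert-butyldimethylsilyl)oxy]-6-hydroxy-3-methylhex-1-en-3-yl]-3-methylidene-4-oxobutanoic acid
Conditions: HF·pyridine, pyridine, THF, 0 °C
Reagents that add atoms: none
Why: Buffered HF·pyridine cleaves the unhindered primary silyl ether at C7 much faster than the secondary one at C8; acid, ester and alkenes are inert and no stereocenter is involved.

Step 8
Reactants: 13 the C7 alcohol
Product: 14 (2R)-4-tert-butoxy-2-[(3S,5S)-5-[(tert-butyldimethylsilyl)oxy]-3-methyl-6-oxohex-1-en-3-yl]-3-methylidene-4-oxobutanoic acid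
Conditions: Dess–Martin periodinane, CH2Cl2, 0 to 25 °C
Reagents that add atoms: none
Why: Dess–Martin oxidation is non-basic, so the α-silyloxy aldehyde should form without epimerization at C8; the carboxylic acid does not interfere.

Step 9
Reactants: 14 the C7 aldehyde; 15 methyl acrylate
Product: 16 (2R)-4-tert-butoxy-2-[(3S,5S)-5-[(tert-butyldimethylsilyl)oxy]-6-hydroxy-7-(methoxycarbonyl)-3-methylocta-1,7-dien-3-yl]-3-methylidene-4-oxobutanoic acid (both C7 epimers)
Conditions: 15 (excess), DABCO (2 equiv), MeOH, 25 °C
Reagents that add atoms: none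
Why: Morita–Baylis–Hillman reaction; α-oxygenated aldehydes are activated acceptors, and the α-substituted acrylate already in the molecule cannot take part. The C6 carboxyl is present as its ammonium carboxylate, which makes C5–H non-acidic, and the new C7 carbinol centre is of no consequence because C7 becomes sp2 in step 10.

Step 10
Reactants: 16 the Baylis–Hillman adduct
Product: 17 (2R)-2-[(3S,5S,6Z)-8-bromo-5-[(tert-butyldimethylsilyl)oxy]-7-(methoxycarbonyl)-3-methylocta-1,6-dien-3-yl]-4-tert-butoxy-3-methylidene-4-oxobutanoic acid
Conditions: NBS, Me2S, CH2Cl2, −20 to 0 °C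
Reagents that add atoms: N-bromosuccinimide, O=C1CCC(=O)N1Br
Why: The alcohol is activated as an alkoxysulfonium ion and bromide attacks in the SN2′ sense at C13, giving the thermodynamically preferred (Z)-2-(bromomethyl)enoate (ester trans to C8); alkenes and the silyl ether are not attacked by this reagent.

Step 11
Reactants: 17 the allylic bromide acid
Product: 19 tert-butyl (3R,4S,6S,7Z)-9-bromo-6-[(tert-butyldimethylsilyl)oxy]-4-ethenyl-3-formyl-8-(methoxycarbonyl)-4-methyl-2-methylidenenon-7-enoate, via acid chloride 18 (not isolated)
Conditions: Me2C=C(Cl)NMe2, CH2Cl2, 0 °C; then LiAlH(OtBu)3, THF, −78 °C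
Reagents that add atoms: none
Why: The chloroenamine converts the acid into the acid chloride under neutral conditions (no HCl, no base, hence no ketene and no enolization at C5); LiAlH(OtBu)3 reduces acid chlorides to aldehydes at −78 °C and leaves both esters, the allylic bromide and the silyl ether. The aldehyde is used at once.

Step 12
Reactants: 19 the C6 aldehyde with the allylic bromide
Product: 22 tert-butyl 8α-[(tert-butyldimethylsilyl)oxy]elema-1,3,11(13)-trien-12,6α-olid-15-oate, via allylchromium species 20 (not isolated), via hydroxy ester 21 (not isolated)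
Conditions: CrCl2, THF, 25 °C, high dilution; then p-TsOH (cat.), CH2Cl2, 25 °C
Reagents that add atoms: none
Why: Intramolecular Nozaki–Hiyama allylation: two equivalents of divalent chromium give the allylchromium species, which adds through C7 to the C6 aldehyde and closes the cyclohexane with the C11=C13 methylene in place. Allylchromium species are configurationally mobile, so closure should run through the chair-like arrangement in which C5, C8, the C6 oxygen and C11 are all equatorial (an axial C6 oxygen would be syn-axial to C14), giving the trans relation at C6/C7. The C6 oxygen then lactonizes onto the methyl ester C12 and not onto the tert-butyl ester C15.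

Step 13
Reactants: 22 the silyl-protected lactone
Product: 23 tert-butyl 8α-hydroxyelema-1,3,11(13)-trien-12,6α-olid-15-oate
Conditions: HF·pyridine, THF, 0 to 25 °C
Reagents that add atoms: none
Why: Fluoride-free-base conditions remove the secondary silyl ether without conjugate addition to the methylene lactone and without lactone migration to O8, which needs alkoxide.

Step 14
Reactants: 23 the C8 alcohol; 24 angelic acid
Product: 26 tert-butyl 8α-(angeloyloxy)elema-1,3,11(13)-trien-12,6α-olid-15-oate, via mixed anhydride 25 (not isolated)
Conditions: 24, 2,4,6-Cl3C6H2COCl, Et3N, toluene, 25 °C; then 23, 80 °C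
Reagents that add atoms: none
Why: Yamaguchi-type acylation through the mixed anhydride without a nucleophilic pyridine catalyst; this avoids the addition–elimination pathway that turns angelates into tiglates, and the hindered aroyl carbonyl directs the alcohol to the angeloyl carbonyl. C8 keeps its configuration (O-acylation).

Step 15
Reactants: 26 the tert-butyl ester
Product: 27 8α-(angeloyloxy)elema-1,3,11(13)-trien-12,6α-olid-15-oic acid (target)
Conditions: CF3CO2H, CH2Cl2, 0 °C
Reagents that add atoms: none
Why: Acidolysis of the tert-butyl ester by loss of 2-methylpropene; lactone, angelate and alkenes tolerate short exposure to the acid at 0 °C, and no stereocenter is involved.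

## Compound list

1 | (R)-glycidol, (2R)-oxiran-2-ylmethanol | C1[C@H](O1)CO | starting material
2 | (2S)-pent-4-yne-1,2-diol | C#CC[C@H](O)CO | intermediate
3 | (4S)-4,5-bis[(tert-butyldimethylsilyl)oxy]pent-1-yne | C#CC[C@H](O[Si](C)(C)C(C)(C)C)CO[Si](C)(C)C(C)(C)C | intermediate
4 | [(1E,4S)-4,5-bis[(tert-butyldimethylsilyl)oxy]-2-methylpent-1-en-1-yl]dimethylalane | C[Al](C)/C=C(\C)C[C@H](O[Si](C)(C)C(C)(C)C)CO[Si](C)(C)C(C)(C)C | intermediate
5 | lithium butyl[(1E,4S)-4,5-bis[(tert-butyldimethylsilyl)oxy]-2-methylpent-1-en-1-yl]dimethylalanate | [Li+].CCCC[Al-](C)(C)/C=C(\C)C[C@H](O[Si](C)(C)C(C)(C)C)CO[Si](C)(C)C(C)(C)C | intermediate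
6 | (2E,5S)-5,6-bis[(tert-butyldimethylsilyl)oxy]-3-methylhex-2-en-1-ol | OC/C=C(\C)C[C@H](O[Si](C)(C)C(C)(C)C)CO[Si](C)(C)C(C)(C)C | intermediate
7 | itaconic anhydride, 3-methylideneoxolane-2,5-dione | C=C1CC(=O)OC1=O | starting material
8 | 4-{[(2E,5S)-5,6-bis[(tert-butyldimethylsilyl)oxy]-3-methylhex-2-en-1-yl]oxy}-2-methylidene-4-oxobutanoic acid | C=C(CC(=O)OC/C=C(\C)C[C@H](O[Si](C)(C)C(C)(C)C)CO[Si](C)(C)C(C)(C)C)C(=O)O | intermediate
9 | 1-tert-butyl 4-[(2E,5S)-5,6-bis[(tert-butyldimethylsilyl)oxy]-3-methylhex-2-en-1-yl] 2-methylidenebutanedioate | C=C(CC(=O)OC/C=C(\C)C[C@H](O[Si](C)(C)C(C)(C)C)CO[Si](C)(C)C(C)(C)C)C(=O)OC(C)(C)C | intermediate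
10 | boron ketene acetal of 9 (O-boron enolate at C6, C4 anti to O–B, (4R,5R)-diazaborolidine on boron) | C=C(C(=O)OC(C)(C)C)/C=C(/OB1N(S(=O)(=O)c2cc(cc(c2)C(F)(F)F)C(F)(F)F)[C@H](c2ccccc2)[C@@H](c2ccccc2)N1S(=O)(=O)c1cc(cc(c1)C(F)(F)F)C(F)(F)F)OC/C=C(\C)C[C@H](O[Si](C)(C)C(C)(C)C)CO[Si](C)(C)C(C)(C)C | intermediate
11 | acyloxyborane of acid 12 (C6 carboxyl bound to the diazaborolidine boron) | C=C[C@](C)(C[C@H](O[Si](C)(C)C(C)(C)C)CO[Si](C)(C)C(C)(C)C)[C@@H](C(=O)OB1N(S(=O)(=O)c2cc(cc(c2)C(F)(F)F)C(F)(F)F)[C@H](c2ccccc2)[C@@H](c2ccccc2)N1S(=O)(=O)c1cc(cc(c1)C(F)(F)F)C(F)(F)F)C(=C)C(=O)OC(C)(C)C | intermediate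
12 | (2R)-4-tert-butoxy-2-[(3S,5S)-5,6-bis[(tert-butyldimethylsilyl)oxy]-3-methylhex-1-en-3-yl]-3-methylidene-4-oxobutanoic acid | C=C[C@](C)(C[C@H](O[Si](C)(C)C(C)(C)C)CO[Si](C)(C)C(C)(C)C)[C@@H](C(=O)O)C(=C)C(=O)OC(C)(C)C | intermediate
13 | (2R)-4-tert-butoxy-2-[(3S,5S)-5-[(tert-butyldimethylsilyl)oxy]-6-hydroxy-3-methylhex-1-en-3-yl]-3-methylidene-4-oxobutanoic acid | C=C[C@](C)(C[C@H](O[Si](C)(C)C(C)(C)C)CO)[C@@H](C(=O)O)C(=C)C(=O)OC(C)(C)C | intermediate
14 | (2R)-4-tert-butoxy-2-[(3S,5S)-5-[(tert-butyldimethylsilyl)oxy]-3-methyl-6-oxohex-1-en-3-yl]-3-methylidene-4-oxobutanoic acid | C=C[C@](C)(C[C@H](O[Si](C)(C)C(C)(C)C)C=O)[C@@H](C(=O)O)C(=C)C(=O)OC(C)(C)C | intermediate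
15 | methyl acrylate | C=CC(=O)OC | starting material
16 | (2R)-4-tert-butoxy-2-[(3S,5S)-5-[(tert-butyldimethylsilyl)oxy]-6-hydroxy-7-(methoxycarbonyl)-3-methylocta-1,7-dien-3-yl]-3-methylidene-4-oxobutanoic acid, mixture of epimers at the carbinol carbon C7 | C=C[C@](C)(C[C@H](O[Si](C)(C)C(C)(C)C)C(O)C(=C)C(=O)OC)[C@@H](C(=O)O)C(=C)C(=O)OC(C)(C)C | intermediate
17 | (2R)-2-[(3S,5S,6Z)-8-bromo-5-[(tert-butyldimethylsilyl)oxy]-7-(methoxycarbonyl)-3-methylocta-1,6-dien-3-yl]-4-tert-butoxy-3-methylidene-4-oxobutanoic acid | C=C[C@](C)(C[C@H](O[Si](C)(C)C(C)(C)C)/C=C(\CBr)C(=O)OC)[C@@H](C(=O)O)C(=C)C(=O)OC(C)(C)C | intermediate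
18 | acid chloride of 17 (C6 carbonyl chloride) | C=C[C@](C)(C[C@H](O[Si](C)(C)C(C)(C)C)/C=C(\CBr)C(=O)OC)[C@@H](C(Cl)=O)C(=C)C(=O)OC(C)(C)C | intermediate
19 | tert-butyl (3R,4S,6S,7Z)-9-bromo-6-[(tert-butyldimethylsilyl)oxy]-4-ethenyl-3-formyl-8-(methoxycarbonyl)-4-methyl-2-methylidenenon-7-enoate | C=C[C@](C)(C[C@H](O[Si](C)(C)C(C)(C)C)/C=C(\CBr)C(=O)OC)[C@@H](C=O)C(=C)C(=O)OC(C)(C)C | intermediate
20 | allylchromium species from 19 (CrCl2 group on C13, drawn as the σ-allyl form) | C=C[C@](C)(C[C@H](O[Si](C)(C)C(C)(C)C)/C=C(\C[Cr](Cl)Cl)C(=O)OC)[C@@H](C=O)C(=C)C(=O)OC(C)(C)C | intermediate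
21 | cyclized hydroxy ester: cyclohexane with 6α-hydroxy, 7β-[1-(methoxycarbonyl)ethenyl], 8α-silyloxy, 5β-[1-(tert-butoxycarbonyl)ethenyl], 10α-ethenyl, 10β-methyl | C=C[C@]1(C)C[C@H](O[Si](C)(C)C(C)(C)C)[C@@H](C(=C)C(=O)OC)[C@H](O)[C@H]1C(=C)C(=O)OC(C)(C)C | intermediate
22 | tert-butyl 8α-[(tert-butyldimethylsilyl)oxy]elema-1,3,11(13)-trien-12,6α-olid-15-oate | C=C[C@]1(C)C[C@H](O[Si](C)(C)C(C)(C)C)[C@H]2C(=C)C(=O)O[C@@H]2[C@H]1C(=C)C(=O)OC(C)(C)C | intermediate
23 | tert-butyl 8α-hydroxyelema-1,3,11(13)-trien-12,6α-olid-15-oate; tert-butyl 2-[(3aR,4S,6S,7R,7aR)-6-ethenyl-4-hydroxy-6-methyl-3-methylidene-2-oxooctahydro-1-benzofuran-7-yl]prop-2-enoate | C=C[C@]1(C)C[C@H](O)[C@H]2C(=C)C(=O)O[C@@H]2[C@H]1C(=C)C(=O)OC(C)(C)C | intermediate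
24 | angelic acid, (2Z)-2-methylbut-2-enoic acid | C/C=C(/C)C(=O)O | starting material
25 | angelic 2,4,6-trichlorobenzoic anhydride | C/C=C(/C)C(=O)OC(=O)c1c(Cl)cc(Cl)cc1Cl | intermediate
26 | tert-butyl 8α-(angeloyloxy)elema-1,3,11(13)-trien-12,6α-olid-15-oate | C=C[C@]1(C)C[C@H](OC(=O)/C(C)=C\C)[C@H]2C(=C)C(=O)O[C@@H]2[C@H]1C(=C)C(=O)OC(C)(C)C | intermediate
27 | 2-[(3aR,4S,6S,7R,7aR)-6-ethenyl-6-methyl-3-methylidene-4-{[(2Z)-2-methylbut-2-enoyl]oxy}-2-oxooctahydro-1-benzofuran-7-yl]prop-2-enoic acid (CNP0256928.3) | C=C[C@]1(C)C[C@H](OC(=O)/C(C)=C\C)[C@H]2C(=C)C(=O)O[C@@H]2[C@H]1C(=C)C(=O)O | target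

## Step count and least certain steps

Total step count: 15. Longest linear sequence: 15 steps, from 1 to 27 (7, 15 and 24 are commercial and enter directly).

Step 6 (key step). The most likely failures are loss of enolate geometry or poor facial discrimination by the controller, which would erode the C5/C10 relation or its absolute sense, and migration of the C3=C4 double bond into conjugation during enolization, because the C5 protons are doubly activated. The fallback replaces reagent control by 1,3-chirality transfer. It sets out from 6 and returns at 12.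
- Oxidation of 6 with MnO2 gives (2E,5S)-5,6-bis[(tert-butyldimethylsilyl)oxy]-3-methylhex-2-enal F1.
- Catalytic enantioselective methyl addition (Me2Zn, Ti(OiPr)4, the enantiomer of a chiral bis(sulfonamide) ligand that gives the 2R carbinol) gives (2R,3E,6S)-6,7-bis[(tert-butyldimethylsilyl)oxy]-4-methylhept-3-en-2-ol F2.
- Acylation of F2 with 7 as in step 4 gives the hydrogen itaconate F3, and tert-butylation as in step 5 gives the diester F4.
- A lithium-amide Ireland–Claisen rearrangement (LDA, Me3SiCl, THF, −78 to 25 °C) passes through a chair with the carbinol methyl equatorial, so the carbinol configuration is transferred to C10 and C5, and gives the (E)-prop-1-enyl acid F5.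
- Ethenolysis of F5 (ethylene, second-generation Hoveyda–Grubbs catalyst) trims the propenyl group to the vinyl group of 12.

Step 12. The most likely failure is closure through the diastereomeric transition state with the C6 oxygen axial, which gives the cis-fused lactone; this could happen if the allylmetal does not equilibrate before it adds. A second risk is 1,4-elimination of the C8 silyloxy group from the allylmetal. The fallback corrects C6 by an invertive C–O bond formation instead of relying on the C–C bond-forming transition state. It sets out from 19 and returns at 22: the C6-epimeric, cis-fused lactone F6 is opened with LiOH (THF–H2O, the tert-butyl ester survives) to the 6β-hydroxy acid F7, which is handled as its triethylammonium salt and closed by Mitsunobu lactonization (PPh3, diisopropyl azodicarboxylate, toluene) with inversion at C6.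

Step 9. The most likely failure is slow conversion accompanied by epimerization at C8 through enolization of the α-silyloxy aldehyde by the amine, or conjugate additions during the long reaction time. The fallback changes the bond-forming event to a fast, low-temperature addition of a vinylmetal. It sets out from 14 and returns at 16: hydroalumination of methyl propiolate (i-Bu2AlH, hexamethylphosphoramide, THF, 0 °C) gives the 1-(methoxycarbonyl)vinyl alane, which is added at −78 °C to 14 that has first been converted into its carboxylate salt. No new isolated compound arises.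

Step 11. The most likely failure is over-reduction to the alcohol or, during handling of the aldehyde, epimerization at C5 and migration of the C3=C4 double bond into conjugation with the formyl group. The fallback uses reduction to the alcohol followed by a non-basic re-oxidation. It sets out from 17 and returns at 19: activation as the mixed carbonic anhydride (isobutyl chloroformate, N-methylmorpholine, THF, −15 °C) and reduction with NaBH4 (THF–H2O, 0 °C) give the primary alcohol F8, which is oxidized with Dess–Martin periodinane immediately before step 12.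

## Further compounds

F1 | step 6 | (2E,5S)-5,6-bis[(tert-butyldimethylsilyl)oxy]-3-methylhex-2-enal | O=C/C=C(\C)C[C@H](O[Si](C)(C)C(C)(C)C)CO[Si](C)(C)C(C)(C)C
F2 | step 6 | (2R,3E,6S)-6,7-bis[(tert-butyldimethylsilyl)oxy]-4-methylhept-3-en-2-ol | C[C@@H](O)/C=C(\C)C[C@H](O[Si](C)(C)C(C)(C)C)CO[Si](C)(C)C(C)(C)C
F3 | step 6 | 4-{[(2R,3E,6S)-6,7-bis[(tert-butyldimethylsilyl)oxy]-4-methylhept-3-en-2-yl]oxy}-2-methylidene-4-oxobutanoic acid | C=C(CC(=O)O[C@H](C)/C=C(\C)C[C@H](O[Si](C)(C)C(C)(C)C)CO[Si](C)(C)C(C)(C)C)C(=O)O
F4 | step 6 | 1-tert-butyl 4-[(2R,3E,6S)-6,7-bis[(tert-butyldimethylsilyl)oxy]-4-methylhept-3-en-2-yl] 2-methylidenebutanedioate | C=C(CC(=O)O[C@H](C)/C=C(\C)C[C@H](O[Si](C)(C)C(C)(C)C)CO[Si](C)(C)C(C)(C)C)C(=O)OC(C)(C)C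
F5 | step 6 | (2R)-4-tert-butoxy-2-[(2E,4S,6S)-6,7-bis[(tert-butyldimethylsilyl)oxy]-4-methylhept-2-en-4-yl]-3-methylidene-4-oxobutanoic acid | C/C=C/[C@](C)(C[C@H](O[Si](C)(C)C(C)(C)C)CO[Si](C)(C)C(C)(C)C)[C@@H](C(=O)O)C(=C)C(=O)OC(C)(C)C
F6 | step 12 | tert-butyl 8α-[(tert-butyldimethylsilyl)oxy]elema-1,3,11(13)-trien-12,6β-olid-15-oate (C6 epimer of 22, cis-fused lactone) | C=C[C@]1(C)C[C@H](O[Si](C)(C)C(C)(C)C)[C@H]2C(=C)C(=O)O[C@H]2[C@H]1C(=C)C(=O)OC(C)(C)C
F7 | step 12 | 6β-hydroxy acid from F6: 2-[cyclohexyl]prop-2-enoic acid with 6β-hydroxy, 8α-silyloxy, 5β-[1-(tert-butoxycarbonyl)ethenyl], 10α-ethenyl, 10β-methyl | C=C[C@]1(C)C[C@H](O[Si](C)(C)C(C)(C)C)[C@@H](C(=C)C(=O)O)[C@@H](O)[C@H]1C(=C)C(=O)OC(C)(C)C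
F0 | step 9 | none | none
F8 | step 11 | tert-butyl (3R,4S,6S,7Z)-9-bromo-6-[(tert-butyldimethylsilyl)oxy]-4-ethenyl-3-(hydroxymethyl)-8-(methoxycarbonyl)-4-methyl-2-methylidenenon-7-enoate | C=C[C@](C)(C[C@H](O[Si](C)(C)C(C)(C)C)/C=C(\CBr)C(=O)OC)[C@@H](CO)C(=C)C(=O)OC(C)(C)C
A1 | alternative 1 | (5S)-5-[(tert-butyldimethylsilyl)oxy]-3-ethenylcyclohex-2-en-1-one | C=CC1=CC(=O)C[C@@H](O[Si](C)(C)C(C)(C)C)C1
A2 | alternative 1 | (3R,5S)-5-[(tert-butyldimethylsilyl)oxy]-3-ethenyl-3-methylcyclohexan-1-one (methyl anti to the silyloxy group) | C=C[C@]1(C)C[C@H](O[Si](C)(C)C(C)(C)C)CC(=O)C1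
A3 | alternative 2 | tert-butyl (1(10)E,4Z)-8α-[(tert-butyldimethylsilyl)oxy]germacra-1(10),4,11(13)-trien-12,6α-olid-15-oate | C/C1=C\CC/C(C(=O)OC(C)(C)C)=C/[C@H]2OC(=O)C(=C)[C@@H]2[C@@H](O[Si](C)(C)C(C)(C)C)C1
A4 | alternative 3 | (5S)-5-[(tert-butyldimethylsilyl)oxy]-3-methylcyclohex-2-en-1-one | CC1=CC(=O)C[C@@H](O[Si](C)(C)C(C)(C)C)C1
A5 | alternative 3 | tert-butyl cyclobut-1-ene-1-carboxylate | CC(C)(C)OC(=O)C1=CCC1
A6 | alternative 3 | cis-anti-cis head-to-head photoadduct: tert-butyl 8-[(tert-butyldimethylsilyl)oxy]-6-methyl-10-oxotricyclo[4.4.0.0(2,5)]decane-2-carboxylate, cyclobutane anti to the silyloxy group | C[C@]12C[C@H](O[Si](C)(C)C(C)(C)C)CC(=O)[C@H]1[C@]3(C(=O)OC(C)(C)C)CC[C@H]23
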